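The runs stem from a simulated flask with made-up constants, noise included.

I nearly read the late creep the wrong way. Tuesday's flask and Saturday's colder run crept at nearly the same slope, and that looked as if temperature did little. So I looked at the starts instead.

| setting | Tuesday's | Saturday's | flask |
|---|---|---|---|
| substrate | 12 mM | 12 mM | 12 mM |
| coupling partner | 14.4 mM | 22 mM | 14.4 mM |
| temperature | −20 °C | −35 °C | −20 °C |
| remark | the very flask that is asked about, followed so far | run made earlier |  |
| time |  |  | 8.0 d |

| run | time / d | target / % |
|---|---|---|
| Tuesday's | 1.67 | 13.1 |
| Tuesday's | 3.00 | 14.1 |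
| Tuesday's | 5.00 | 15.5 |
| Tuesday's | 6.00 | 16.1 |
| Saturday's | 1.04 | 3.7 |
| Saturday's | 2.50 | 7.0 |
| Saturday's | 5.00 | 9.1 |
| Saturday's | 8.00 | 11.0 |

(scatter of a reading: 0.3 percentage points)

- target, in percent of the substrate first charged, at 8.0 d
- the remedy with the largest gain of target, or "none" below 2 percentage points (north-east / north-west / west / south / none)
- target present, with what was taken out counted in, in percent of the substrate first charged, after north-west
- target present, with what was taken out counted in, in percent of the substrate first charged, after south

- north-east: at 8.0 d raise the temperature by 20 K, then wait 8.0 d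
- north-west: change nothing and wait 8.0 d more
- west: at 8.0 d add coupling partner, 100% of the amount charged, then wait 8.0 d
- south: at 8.0 d take out 90% of the target then present, then wait 8.0 d

- removed target is counted in
- what was read earlier has a scatter of 0.3 percentage points, one standard deviation
- additions bring no volume worth counting

This note is for whoever takes over the bench. Tuesday's flask stood at 16.1% at 6.00 d. On its last slope I expected 17.4% at 8.0 d.

My scale had a plain zero. I assumed the first slope follows c(coupling partner). If temperature did nothing, Saturday's run would then have started 1.53 times quicker than Tuesday's flask. It did not. The first slope per c(coupling partner), Tuesday's over Saturday's, came to 3.37 for 15.0 K. I call this the warming factor.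

Tuesday's first reading already lay in the bend, since its next slope was lower. So I held the factor as a rough figure, not a bound. Over 20 K it grew to 5.05. Adding coupling partner makes the charge twice as large, which is less. So my note said: leave the coupling partner bottle alone and warm the flask.

The forecast gave 17.3% at 8.0 d, a shade under my line. It gave 22% after north-west and 22.3% after south, and it chose west: “Doubling partner therefore beats warming”.

    2 substrate → self-condensation product (k = 7.51 × 10⁻⁴ M⁻¹ h⁻¹, Ea = 77.0 kJ mol⁻¹)
    intermediate A → side product (k = 0.0126 h⁻¹, Ea = 93.0 kJ mol⁻¹)
    substrate → intermediate A (k = 0.0129 h⁻¹, Ea = 83.0 kJ mol⁻¹)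
    substrate + coupling partner ⇌ intermediate B (K = 2400 M⁻¹, k = 2.41 M⁻¹ h⁻¹, Ea = 46.0 kJ mol⁻¹, ΔH = −56.0 kJ mol⁻¹)
    substrate + coupling partner → target (k = 0.669 M⁻¹ h⁻¹, Ea = 67.0 kJ mol⁻¹)
    (constants at −20 °C)

Tuesday's flask stood at 16.1% at 8.0 d. It gave 17.4% after north-west and 17.4% after south. Of the options north-east was best, gaining 11 percentage points against 1.9 points for west. At 8.00 d, intermediate B, the resting state, held 49.3% of the substrate. The gain from waiting times my warming factor for 20 K gave 6.3 points, below the gain the warming brought. Dividing the flask's 16.1% by my warming factor gave 4.79%, and a run at −35 °C with the flask's 14.4 mM of coupling partner made 8.49% at 8.00 d.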